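## Retrosynthetic overview

1. The C4–C6' interflavan bond is cut last. It is made biomimetically, by Friedel–Crafts attack of 8-bromo-tri-O-benzyl-epiafzelechin on a C4 cation of the upper flavan; this sets C4 trans to the C2 aryl group. All rings and both stereocentres of the lower unit come from (−)-epiafzelechin.
2. Ring C is the only ring that is built. It is cut at C3–C4 and O1–C8a into a sulfur-stabilised benzylic carbanion on ring A (fluorine on C8a) and the (R)-oxirane that carries ring B. One anionic [3+3] annulation forms both bonds.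
3. Enabling feature: C4 is benzylic to ring A and para to O7, so one phenylsulfanyl group lets it act as a carbanion (step 6) and then as a cation (step 9). C8a is an aromatic carbon of ring A ortho to C4a and can carry fluoride for displacement by O1. C2 is a benzylic carbinol carbon that an epoxide delivers with its configuration intact.
4. Order of ring formation: rings A and B are bought as arenes, ring C is closed in step 6, the lower unit is attached in step 9, and all benzyl ethers and the bromine fall in step 10.

Key step: step 6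

Remark: (−)-epiafzelechin (2R,3R) is taken as a purchasable natural product, and its tribenzyl ether is assumed to brominate at C8 before C6 as the catechin ethers do; locants are flavan locants, primed for the lower unit.

## Route

Step 1
Reactants: 1 2-fluoro-4-hydroxybenzaldehyde
Product: 2 4-(benzyloxy)-2-fluorobenzaldehyde
Conditions: BnBr, K2CO3, DMF, rt
Reagents that add atoms: benzyl bromide, BrCc1ccccc1
Why: Williamson etherification of the only acidic OH should be clean, and the benzyl ether withstands the strong bases and the silver salt that follow before it falls in step 10.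

Step 2
Reactants: 2 4-(benzyloxy)-2-fluorobenzaldehyde
Product: 3 [4-(benzyloxy)-2-fluorophenyl]methanol
Conditions: NaBH4, MeOH/THF, 0 °C
Reagents that add atoms: none
Why: Borohydride reduction of an aryl aldehyde is chemoselective and leaves the aryl fluoride and the benzyl ether untouched.

Step 3
Reactants: 3 [4-(benzyloxy)-2-fluorophenyl]methanol
Product: 4 4-(benzyloxy)-2-fluorobenzyl phenyl sulfide
Conditions: PhSSPh, n-Bu3P, THF, rt
Reagents that add atoms: diphenyl disulfide, c1ccc(SSc2ccccc2)cc1
Why: The Hata disulfide/phosphine condensation should replace the primary benzylic OH by SPh under neutral conditions, which avoids an electron-rich benzyl halide.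

Step 4
Reactants: 5 2-bromo-1-[4-(benzyloxy)phenyl]ethan-1-one
Product: 6 (1R)-1-[4-(benzyloxy)phenyl]-2-bromoethan-1-ol
Conditions: (R)-2-methyl-CBS-oxazaborolidine (10 mol%), BH3·SMe2, THF, 0 °C
Reagents that add atoms: none
Why: Corey–Bakshi–Shibata reduction, for which α-bromoacetophenones are standard substrates, should deliver hydride to the face that gives the (R) carbinol (aryl as the large group, CH2Br as the small one), and this catalyst-controlled step sets the carbon that becomes C2 of the target.

Step 5
Reactants: 6 (1R)-1-[4-(benzyloxy)phenyl]-2-bromoethan-1-ol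
Product: 7 (2R)-2-[4-(benzyloxy)phenyl]oxirane
Conditions: NaOH (2 M aq), THF, 0 °C to rt
Reagents that add atoms: none
Why: Intramolecular Williamson closure takes place at the CH2Br carbon, so the benzylic stereocentre is not touched and stays (R); the acid-sensitive p-alkoxystyrene oxide is kept basic and used without chromatography on silica.

Step 6
Reactants: 4 4-(benzyloxy)-2-fluorobenzyl phenyl sulfide; 7 (2R)-2-[4-(benzyloxy)phenyl]oxirane
Product: 10 (2S)-7-(benzyloxy)-2-[4-(benzyloxy)phenyl]-4-(phenylsulfanyl)chromane (both C4 epimers), via lithiated sulfide 8 (not isolated), via open-chain lithium alkoxide 9 (not isolated)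
Conditions: LiN(i-Pr)2 (1.05 equiv), THF, −78 to −40 °C; 7, DMPU, −78 to 0 °C; then KOt-Bu (1.0 equiv), DMSO, 60 °C
Reagents that add atoms: none
Why: Proposed new method: LiN(i-Pr)2 removes the benzylic proton of 4, which is acidified by the sulfur substituent and by ring A, to give 8; 8 opens oxirane 7 by SN2 attack at its unsubstituted CH2 carbon (C3–C4 bond, alkoxide 9), and once potassium and DMSO are added the C2 alkoxide of 9 displaces fluoride from C8a by addition–elimination (SNAr), a 6-exo-trig closure of ring C in which the charge is pushed onto C8 and the O1–C8a bond forms. The closest known reactions are the terminal opening of aryloxiranes by sulfur-stabilised benzylic organolithiums and the alkoxide SNAr cyclisation of 3-(2-fluoroaryl)propan-1-ols to chromans; new is their fusion into one annulation on a fluoroarene that is activated only by the inductive pull of the meta benzyloxy group. C2 is not formed here: none of its bonds is broken, so the (R) centre of 7 becomes C2 (S) of 10 unchanged in space (only the CIP priorities change). C4 is the one new stereocentre; it forms without control, and both epimers are carried on because C4 is made planar again in step 9. The step needs benzylic rather than ring metalation (secured by the sulfur group and an amide base at low temperature), attack at the CH2 end of the epoxide (secured by the SN2 character of a soft carbanion in THF/DMPU) and an oxygen anion rather than a ring-deactivating carbanion during SNAr (secured because the α-sulfanyl C–H of 9 is less acidic than its OH).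

Step 7
Reactants: 11 (−)-epiafzelechin [(2R,3R)-2-(4-hydroxyphenyl)chromane-3,5,7-triol]
Product: 12 (2R,3R)-5,7-bis(benzyloxy)-2-[4-(benzyloxy)phenyl]chroman-3-ol
Conditions: BnBr (3.3 equiv), K2CO3, DMF, 0 °C to rt
Reagents that add atoms: benzyl bromide, BrCc1ccccc1
Why: Carbonate deprotonates only the three phenols, so O-benzylation should spare the secondary 3-OH, as in the preparation of benzyl-protected catechins.

Step 8
Reactants: 12 (2R,3R)-5,7-bis(benzyloxy)-2-[4-(benzyloxy)phenyl]chroman-3-ol
Product: 13 (2R,3R)-5,7-bis(benzyloxy)-2-[4-(benzyloxy)phenyl]-8-bromochroman-3-ol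
Conditions: NBS (1.0 equiv), CH2Cl2, −78 °C to rt
Reagents that add atoms: N-bromosuccinimide, O=C1CCC(=O)N1Br
Why: Electrophilic bromination of 5,7-di-O-benzyl flavan-3-ols takes place at C8 first, which blocks that position and leaves C6 as the only free nucleophilic carbon of the phloroglucinol ring.

Step 9
Reactants: 10 (2S)-7-(benzyloxy)-2-[4-(benzyloxy)phenyl]-4-(phenylsulfanyl)chromane; 13 (2R,3R)-5,7-bis(benzyloxy)-2-[4-(benzyloxy)phenyl]-8-bromochroman-3-ol (2.5 equiv, excess recovered)
Product: 15 (2R,3R)-5,7-bis(benzyloxy)-2-[4-(benzyloxy)phenyl]-6-{(2S,4R)-7-(benzyloxy)-2-[4-(benzyloxy)phenyl]chroman-4-yl}-8-bromochroman-3-ol, via flavan-4-yl cation 14 (not isolated)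
Conditions: AgBF4 (1.5 equiv), THF, −40 to 0 °C
Reagents that add atoms: none
Why: In this known silver-promoted thioether interflavan coupling (Friedel–Crafts type), AgBF4 pulls off benzenethiolate to give the 7-alkoxy-stabilised benzylic cation 14 from either C4 epimer of 10, and C6' of 13 (C8' blocked by bromine) should add to C4 quasi-axially on the face away from the pseudo-equatorial C2 aryl group, which sets C4 as (R) (2,4-trans) in the way the biogenesis of 4-arylflavans is thought to do, any 2,4-cis epimer being removed by chromatography.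

Step 10
Reactants: 15 (2R,3R)-5,7-bis(benzyloxy)-2-[4-(benzyloxy)phenyl]-6-{(2S,4R)-7-(benzyloxy)-2-[4-(benzyloxy)phenyl]chroman-4-yl}-8-bromochroman-3-ol
Product: 16 (2R,3R)-6-[(2S,4R)-7-hydroxy-2-(4-hydroxyphenyl)chroman-4-yl]-2-(4-hydroxyphenyl)chromane-3,5,7-triol (CNP0167324.2)
Conditions: H2 (1 atm), Pd(OH)2/C, Et3N, THF/MeOH/H2O, rt
Reagents that add atoms: none
Why: Hydrogenolysis should remove the five O-benzyl groups and the C8' bromine in one operation (Et3N takes up the HBr), while the cyclic benzylic C2–O bonds and the C4–C6' bond are expected to survive, as they do in the deprotection of benzylated, bromine-capped proanthocyanidins.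

## Compound list

1 | 2-fluoro-4-hydroxybenzaldehyde | O=Cc1ccc(O)cc1F | starting material
2 | 4-(benzyloxy)-2-fluorobenzaldehyde | O=Cc1ccc(OCc2ccccc2)cc1F | intermediate
3 | [4-(benzyloxy)-2-fluorophenyl]methanol | OCc1ccc(OCc2ccccc2)cc1F | intermediate
4 | 4-(benzyloxy)-2-fluorobenzyl phenyl sulfide | Fc1cc(OCc2ccccc2)ccc1CSc1ccccc1 | intermediate
5 | 2-bromo-1-[4-(benzyloxy)phenyl]ethan-1-one | O=C(CBr)c1ccc(OCc2ccccc2)cc1 | starting material
6 | (1R)-1-[4-(benzyloxy)phenyl]-2-bromoethan-1-ol | O[C@@H](CBr)c1ccc(OCc2ccccc2)cc1 | intermediate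
7 | (2R)-2-[4-(benzyloxy)phenyl]oxirane | C(c1ccccc1)Oc1ccc([C@@H]2CO2)cc1 | intermediate
8 | [4-(benzyloxy)-2-fluorophenyl](phenylsulfanyl)methyllithium (lithiated sulfide) | [Li]C(Sc1ccccc1)c1ccc(OCc2ccccc2)cc1F | intermediate
9 | lithium (1S)-1-[4-(benzyloxy)phenyl]-3-[4-(benzyloxy)-2-fluorophenyl]-3-(phenylsulfanyl)propan-1-olate (both C3 epimers) | [Li+].[O-][C@@H](CC(Sc1ccccc1)c1ccc(OCc2ccccc2)cc1F)c1ccc(OCc2ccccc2)cc1 | intermediate
10 | (2S)-7-(benzyloxy)-2-[4-(benzyloxy)phenyl]-4-(phenylsulfanyl)chromane (both C4 epimers) | C(c1ccccc1)Oc1ccc([C@@H]2CC(Sc3ccccc3)c3ccc(OCc4ccccc4)cc3O2)cc1 | intermediate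
11 | (−)-epiafzelechin, (2R,3R)-2-(4-hydroxyphenyl)chromane-3,5,7-triol | Oc1cc(O)c2C[C@@H](O)[C@@H](c3ccc(O)cc3)Oc2c1 | starting material
12 | (2R,3R)-5,7-bis(benzyloxy)-2-[4-(benzyloxy)phenyl]chroman-3-ol | C(c1ccccc1)Oc1cc(OCc2ccccc2)c2C[C@@H](O)[C@@H](c3ccc(OCc4ccccc4)cc3)Oc2c1 | intermediate
13 | (2R,3R)-5,7-bis(benzyloxy)-2-[4-(benzyloxy)phenyl]-8-bromochroman-3-ol | C(c1ccccc1)Oc1cc(OCc2ccccc2)c2C[C@@H](O)[C@@H](c3ccc(OCc4ccccc4)cc3)Oc2c1Br | intermediate
14 | (2S)-7-(benzyloxy)-2-[4-(benzyloxy)phenyl]chroman-4-ylium tetrafluoroborate | F[B-](F)(F)F.C(c1ccccc1)Oc1ccc([C@@H]2C[CH+]c3ccc(OCc4ccccc4)cc3O2)cc1 | intermediate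
15 | (2R,3R)-5,7-bis(benzyloxy)-2-[4-(benzyloxy)phenyl]-6-{(2S,4R)-7-(benzyloxy)-2-[4-(benzyloxy)phenyl]chroman-4-yl}-8-bromochroman-3-ol | C(c1ccccc1)Oc1ccc([C@@H]2C[C@@H](c3c(OCc5ccccc5)c(Br)c4c(c3OCc5ccccc5)C[C@@H](O)[C@@H](c3ccc(OCc5ccccc5)cc3)O4)c3ccc(OCc5ccccc5)cc3O2)cc1 | intermediate
16 | (2R,3R)-6-[(2S,4R)-7-hydroxy-2-(4-hydroxyphenyl)chroman-4-yl]-2-(4-hydroxyphenyl)chromane-3,5,7-triol | Oc1ccc([C@@H]2C[C@@H](c3c(O)cc4c(c3O)C[C@@H](O)[C@@H](c3ccc(O)cc3)O4)c3ccc(O)cc3O2)cc1 | target

## Step count and risks

Total step count: 10. Longest linear sequence: 6 steps (1, 2, 3, 6, 9, 10).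

**Step 6 (proposed new method).** What may go wrong: metalation at the ring carbon between fluorine and the benzyloxy group (followed by loss of LiF) instead of at the benzylic carbon, or failure of the barely activated fluoroarene to undergo ring-closing SNAr. The fallback uses known chemistry, sets out from 7 and returns at 10; it uncouples the two bond formations and makes the aryl–oxygen bond by copper catalysis on a bromoarene. Commercial 2-bromo-4-hydroxybenzaldehyde is taken through the operations of steps 1 to 3 to give 4-(benzyloxy)-2-bromobenzaldehyde F1, then [4-(benzyloxy)-2-bromophenyl]methanol F2, then 4-(benzyloxy)-2-bromobenzyl phenyl sulfide F3. F3 is lithiated with LiN(i-Pr)2 at −78 °C and added to 7; aqueous work-up gives the isolated alcohol (1S)-1-[4-(benzyloxy)phenyl]-3-[4-(benzyloxy)-2-bromophenyl]-3-(phenylsulfanyl)propan-1-ol F4. CuI (10 mol%), 3,4,7,8-tetramethyl-1,10-phenanthroline and Cs2CO3 in toluene at 110 °C then close ring C by intramolecular Ullmann etherification, with retention at C2, to give 10.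

**Step 9.** What may go wrong: ionisation of the C–S bond may stall or reverse through recapture of the cation by thiolate, the cation may lose the C3 proton faster than the hindered C6' attacks, and face selectivity at C4 may be modest. The fallback sets out from 10 and returns at 15; it generates the same cation catalytically from an alkene, without silver or thiolate. One equivalent of mCPBA at −78 °C oxidises 10 to (2S)-4-(benzenesulfinyl)-7-(benzyloxy)-2-[4-(benzyloxy)phenyl]chromane F5. Warming F5 in toluene over NaHCO3, in the dark and below 80 °C, eliminates benzenesulfenic acid to give (2S)-7-(benzyloxy)-2-[4-(benzyloxy)phenyl]-2H-chromene F6. Acid-catalysed hydroarylation of F6 with 13 (TfOH, 10 mol%, CH2Cl2, −40 °C; the classical flav-3-ene/phenol route to 4-arylflavans) protonates C3 and lets C6' add to C4, giving 15. The lower temperature that this catalytic variant allows should favour attack trans to the C2 aryl group.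

**Step 10.** What may go wrong: hydrogenolysis may stop before the aryl bromide is reduced, or go on to open the benzylic C2–O bonds of the two pyran rings. The fallback sets out from 15 and returns at 16; it removes bromine and benzyl groups in two non-hydrogenolytic operations. n-Bu3SnH/AIBN in toluene at 100 °C replaces the bromine by hydrogen to give (2R,3R)-5,7-bis(benzyloxy)-2-[4-(benzyloxy)phenyl]-6-{(2S,4R)-7-(benzyloxy)-2-[4-(benzyloxy)phenyl]chroman-4-yl}chroman-3-ol F7. BCl3 with pentamethylbenzene as cation scavenger in CH2Cl2 at −78 °C then cleaves the five benzyl ethers to give 16.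

Further compounds
F1 | step 6 | 4-(benzyloxy)-2-bromobenzaldehyde | O=Cc1ccc(OCc2ccccc2)cc1Br
F2 | step 6 | [4-(benzyloxy)-2-bromophenyl]methanol | OCc1ccc(OCc2ccccc2)cc1Br
F3 | step 6 | 4-(benzyloxy)-2-bromobenzyl phenyl sulfide | Brc1cc(OCc2ccccc2)ccc1CSc1ccccc1
F4 | step 6 | (1S)-1-[4-(benzyloxy)phenyl]-3-[4-(benzyloxy)-2-bromophenyl]-3-(phenylsulfanyl)propan-1-ol (both C3 epimers) | O[C@@H](CC(Sc1ccccc1)c1ccc(OCc2ccccc2)cc1Br)c1ccc(OCc2ccccc2)cc1
F5 | step 9 | (2S)-4-(benzenesulfinyl)-7-(benzyloxy)-2-[4-(benzyloxy)phenyl]chromane | C(c1ccccc1)Oc1ccc([C@@H]2CC(S(=O)c3ccccc3)c3ccc(OCc4ccccc4)cc3O2)cc1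
F6 | step 9 | (2S)-7-(benzyloxy)-2-[4-(benzyloxy)phenyl]-2H-chromene | C(c1ccccc1)Oc1ccc([C@@H]2C=Cc3ccc(OCc4ccccc4)cc3O2)cc1
F7 | step 10 | (2R,3R)-5,7-bis(benzyloxy)-2-[4-(benzyloxy)phenyl]-6-{(2S,4R)-7-(benzyloxy)-2-[4-(benzyloxy)phenyl]chroman-4-yl}chroman-3-ol | C(c1ccccc1)Oc1ccc([C@@H]2C[C@@H](c3c(OCc5ccccc5)cc4c(c3OCc5ccccc5)C[C@@H](O)[C@@H](c3ccc(OCc5ccccc5)cc3)O4)c3ccc(OCc5ccccc5)cc3O2)cc1
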